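In a one-step world, substrate and reagent in the reaction phase go to target, and at a given [reagent in the reaction phase] one equilibrium constant gives the fraction left; this flask has more around that step.

    reagent in the reaction phase ⇌ reagent in the second phase, rate k1*([reagent in the reaction phase] - [reagent in the second phase]/K1) per volume of the first phase (K1 = 0.463, k1 = 0.0151 /min)
    substrate + reagent in the reaction phase ⇌ target (K2 = 160 /M, k2 = 1.67 /M/min)
    reagent in the reaction phase → decomposed reagent (k3 = 0.00426 /min)
    target ⇌ isomer of the product (K4 = 1.03, k4 = 0.0432 /min)

substrate 10 mM; reagent in the second phase 18.0 mM; time 6.0 h; volume of the second phase over the first 2.0

- amber: doubling the amount of reagent in the second phase, all else as stated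
- grey: doubling the transfer coefficient of step 1, all else as stated

- in the second phase: reagent in the second phase; everything else is in the first
- charges count per volume of the first phase; a concentration in a rate is the amount of a species over the volume of its own phase; every rate counts per litre of the first phase
- run time (flask): 6.0 h

1. the target standing at 6.0 h, as a percentage of the substrate charged
2. the change that raises the amount of target at 6.0 h, in percent of the substrate charged most ("none" if none brings more than 2 percentage points) (amber / grey / none)
3. amount of target at 6.0 h, in percent of the substrate charged, after grey

I draw the curve of the target and reckon with the fraction of substrate left. At the start [reagent in the reaction phase] is zero, so the target leaves flat. Reagent in the second phase enters the reaction phase at 0.294 mM/min at first, and the phases approach their partition with a half-life of 22.1 min, which I take as the first knee. Target and isomer relax in 8.14 min, faster than that, so I count them as one bound stock.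

Once the phases stand at their partition, unbound reagent in both phases together is 1.93 times [reagent in the reaction phase], so decomposition halves it in 5.22 h. I guess 5.00 mM bound, and the rest of the charge, decaying until 6.0 h, leaves [reagent in the reaction phase] at 3.04 mM. At that level the binding step relaxes in 67.8 min, which is shorter than the reagent's decline, so the curve bends into a slowly sinking level: thermodynamic control.

I reckon that level with the holding factor 325 /M, the bound stock over free substrate per unit of [reagent in the reaction phase]. The fraction left is one over one plus the holding factor times [reagent in the reaction phase]. This gives 50.3% of the substrate left, which closes on my guess of what is bound, and a target of 24.5%.

For amber I guess 6.67 mM bound, which gives [reagent in the reaction phase] at 6.87 mM and a target of 34.0%, so amber is my choice. Grey moves the knee, and 22.1 min is short against 6.0 h, so I keep 24.5% for it.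

The forecast says 25.5% (23% to 28%), a little above mine, names amber, and gives 24.8% after grey (22% to 27.5%), since “faster transfer only speeds the approach”.

The simulation gives 26.1%, 25.9% after grey, and amber as the best change, worth 9.3 percentage points. In this flask [reagent in the reaction phase] stands at 3.15 mM at 6.00 h, and the holding factor turns that into 49.4% of substrate left, against 46.8% standing. The neighbour flask with 40 mM of substrate has [reagent in the reaction phase] at 1.35 mM, so the same factor gives 69.5% left and 15.0% target. That neighbour flask holds 68.6% of substrate and 15.4% of target.

All constants belong to no real substance.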